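All runs stem from a simulated flask with made-up constants; scatter was added.

Start from a leftover: the left-handed substrate still in the gamma flask.

the same everywhere: partner 1.25 M; precatalyst 50 mM

| run | left-handed substrate | right-handed substrate | remark | time |
|---|---|---|---|---|
| gamma | 0.50 M | 0.50 M | the very flask that is asked about, followed so far |  |
| alpha | 1 M | 1 M | run made earlier |  |
| flask | 0.50 M | 0.50 M |  | 3.0 d |

| run | time / h | left-handed product / % | right-handed product / % | left-handed substrate / % |
|---|---|---|---|---|
| gamma | 4.00 | 2.0 | 0.4 | 48.8 |
| gamma | 8.00 | 3.2 | 0 | 47.1 |
| gamma | 10.0 | 4.4 | 0.2 | 46.9 |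
| gamma | 15.0 | 5.5 | 0.7 | 45.6 |
| alpha | 4.00 | 1.2 | 0.3 | 49.0 |
| alpha | 10.0 | 4.2 | 0 | 47.1 |
| alpha | 20.0 | 6.6 | 0.5 | 45.2 |
| alpha | 30.0 | 8.7 | 0.8 | 44.7 |

(each reading ± 0.5 percentage points)

- excess of left-handed product over right-handed product in the product at 80 min
- excess of left-handed product over right-handed product in the product at 3.0 d
- part of the left-handed substrate and right-handed substrate charged together that has reacted at 3.0 d

- free catalyst is single-handed; left-handed substrate and right-handed substrate are mirror images of each other, charged as a racemate, each of them at the stated concentration
- on the list of suspects stand: partner + free catalyst + right-handed substrate -> free catalyst + right-handed product; left-handed substrate <-> right-handed substrate; partner -> decomposed reagent; partner + precatalyst -> free catalyst + spent reagent; 2 free catalyst -> spent catalyst; partner + free catalyst + left-handed substrate -> free catalyst + left-handed product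
- an excess is the difference of the two amounts in percent of their sum
- an excess is below zero if the other one leads

Add the left-handed product to that leftover, then subtract the left-handed half of the charge. In gamma at 15.0 h this leaves 1.1 percentage points, the refill that came over from the right-handed substrate by racemization. The balance gives the gap, [right-handed substrate] − [left-handed substrate], as 2.6 points.

Let the gap grow evenly from zero. Refill over the area under the gap is then the racemization constant, which is 0.0564 h⁻¹ in gamma. The alpha run at 20.0 h is a second way, from other readings, and gives 0.0720 h⁻¹. Its row at 30.0 h parts from these with 0.206 h⁻¹. But that gap, 1.1 points, is smaller than its own scatter of 1.2 points, so that row cheats and I drop it.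

I carry the mean, 0.0642 h⁻¹, the racemization constant. With it comes a rule: the holding gap is the rate of making left-handed product over twice this constant. In gamma that rate is 0.003667 h⁻¹ as a fraction of the charge, slower than the forward racemization of 0.0293 h⁻¹. So the substrates stay close.

My pooled product readings give an excess of 85.0%.

The forecast says 85% (76% to 93%) at 80 min, 84% (75% to 92%) at 3.0 d, and 14.5% reacted (12% to 18%): “Racemization keeps the substrate nearly racemic, so the excess barely drops.”

The flask gives 92.3% at 80 min, 92.0% at 3.0 d, and 13.2% reacted. At 0.300 d the right-handed product stands at 0.102%, less than the scatter of a reading.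

    partner + free catalyst + right-handed substrate → free catalyst + right-handed product (k = 1.42 × 10⁻⁴ L² mol⁻² min⁻¹)
    left-handed substrate ⇌ right-handed substrate (k = 8.68 × 10⁻⁴ min⁻¹)
    partner → decomposed reagent (k = 4.82 × 10⁻⁴ min⁻¹)
    partner + precatalyst → free catalyst + spent reagent (k = 0.00505 L mol⁻¹ min⁻¹)
    2 free catalyst → spent catalyst (k = 0.00134 L mol⁻¹ min⁻¹)
    partner + free catalyst + left-handed substrate → free catalyst + left-handed product (k = 0.00357 L² mol⁻² min⁻¹)

In the neighbour flask with 0.013 M of precatalyst, 4.46% reacts and the excess at 3.0 d is 92.3%. Put into the rule with the carried constant, itself a reading from the runs with their scatter, the 4.28% of left-handed product in this neighbour flask gives an estimated mean holding gap of 0.46 points, and there 95% of the left-handed and 96% of the right-handed substrate remain.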